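Gamma is the flask in which second end groups are fed into first end groups at 35 °C. The question is how many links stand at the end of such a feed.

| setting | maple | cedar | larch | gamma | theta | delta | alpha |
|---|---|---|---|---|---|---|---|
| first end groups | 0.40 M | 0.40 M | 0.40 M | 0.40 M | 0.40 M | 0.40 M (fed, over 15 min) | 0.40 M |
| second end groups | 0.98 equiv | 0.49 equiv | 0.73 equiv | 0.980 equiv (fed, over 15 min) | 0.980 equiv (fed, over 15 min) | 0.980 equiv | 0.980 equiv |
| temperature | 20 °C | 35 °C | 20 °C | 35 °C |  | 35 °C |  |
| remark | run made earlier | run made earlier | run made earlier | all else is in the flask from the start; the feed brings no volume worth counting | the addition at −5 °C, then warmed to 35 °C; the feed brings no volume worth counting | all else is in the flask from the start; the feed brings no volume worth counting | everything together at the start at −5 °C, warmed to 35 °C at 15 min |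
| time |  |  |  | 20 min | 20 min | 20 min | 20 min |

| run | time / min | links / % | first end groups / % |
|---|---|---|---|
| maple | 4.00 | 17.0 | 6.4 |
| maple | 8.00 | 17.6 | 5.6 |
| maple | 12.0 | 17.7 | 4.5 |
| maple | 15.0 | 17.4 | 4.8 |
| maple | 20.0 | 16.1 | 4.2 |
| maple | 25.0 | 15.9 | 5.9 |
| cedar | 1.50 | 3.7 | 46.4 |
| cedar | 5.00 | 3.4 | 39.4 |
| cedar | 8.00 | 3.6 | 34.9 |
| cedar | 12.0 | 2.1 | 29.9 |
| cedar | 20.0 | 2.8 | 24.1 |
| cedar | 25.0 | 2.6 | 21.3 |
| larch | 8.00 | 10.3 | 25.7 |
| larch | 15.0 | 10.9 | 24.4 |
| larch | 25.0 | 9.5 | 22.6 |
| larch | 30.0 | 10.3 | 20.4 |
| larch | 40.0 | 9.4 | 19.5 |
| larch | 50.0 | 8.6 | 18.5 |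

(each reading ± 0.5 percentage points)

* the flask with the highest amount of links, in percent of the first end groups charged ("all alike" if they lie within 1.5 percentage points) (gamma / theta / delta / alpha / all alike)
* final links, as a percentage of the first end groups charged, in gamma
* final links, as a percentage of the first end groups charged, in theta
* final links, as a percentage of the first end groups charged, in delta
* final links, as a percentage of the first end groups charged, in alpha



In each run the first end groups drop fast, then creep. Cedar already stands at 46.4% after 1.50 min; this first reading bounds its fast coupling time from above and does not measure it. At the first reading, part of what was consumed stands as links and the rest is unread. Links over that rest is a selectivity factor: 0.0741 in cedar, 0.222 in maple and 0.161 in larch. Maple over larch reads 1.38, and their equivalents stand at 1.34, so at one temperature the factor tracks the second end groups charged.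

My own reckoning scales cedar's factor by 2.00 for equivalents and by 0.100 for that upper bound on the coupling time over the feed time, giving 0.0148. This is the feed number, the links made per other coupling while a feed keeps the second end groups thin. My reckoning therefore puts gamma's links at or below about 1.48%. One number is not enough, though: cedar's links drift from 3.7% to 2.6%, and theta and alpha begin at −5 °C, where no run stands.

The forecast names alpha as highest, with gamma 7%, theta 19%, delta 12% and alpha 20%. Of the cold flasks it says “Extrapolated, links are higher if locked in”. Its gamma stands above my reckoning.

The flasks give gamma 0.00744%, theta 11.8%, delta 2.42% and alpha 19.4%, so alpha stands highest.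

    2 first end groups → homo dimer (k = 0.00237 /M/s, Ea = 57.0 kJ/mol)
    first end groups + second end groups ⇌ links (K = 117 /M, k = 0.0553 /M/s, Ea = 71.0 kJ/mol, ΔH = −17.0 kJ/mol)
    first end groups + second end groups → rings, rate k3*[first end groups] as long as [second end groups] is above zero (k = 0.0583 /s, Ea = 87.0 kJ/mol)
    second end groups → decomposed reagent (k = 0.00478 /s, Ea = 90.0 kJ/mol)
    (constants at 35 °C)

Gamma's links lie below its feed number, beside rings at 69.9% and homo dimer at 30.1%. The neighbour repeats gamma with first end groups at 0.24 M. Scaling the feed number by concentration gives 0.00890, which puts its links at or below about 0.890%. That neighbour ends with 0.00579% links, and its rings stand at 77.9%.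

The readings are simulated for an exercise, noise included.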